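## Retrosynthetic overview
1. The furanone ring is formed last. Target 43 comes from desilylation of 42, and 42 comes from gold-catalysed 5-endo-dig attack of the C10 hydroxyl on the ten-membered ynone 41.
2. The ten-membered carbocycle is closed at C1–C2 by a Nozaki–Hiyama–Kishi reaction of iodoalkyne aldehyde 38.
3. C13 is added by Mannich methylenation. The C8 isovalerate follows Felkin–Anh reduction of the C8 ketone 28, which is unmasked by a Nef reaction.
4. The key C7–C8 bond comes from intermolecular nitro-Michael addition of nitroalkane 24 (fragment 2: C1, C8–C10, C14, from (S)-lactic acid) to butenolide 14 (fragment 1: C2–C7, C11, C12, C15, from L-glutamic acid).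
5. Ring order: lactone (from glutamic acid), then carbocycle, then furanone.

Assumption: positions are given in germacrane numbering (C1 ketone, C2=C3, C4=C15H2, C5 carbinol, C6 lactone carbinol, C7, C8 ester carbinol, C9H2, C10, C11=C13H2, C12 lactone C=O, C14 methyl). Centres that are mixtures and are erased later are drawn without configuration.

## Fragment 1 (steps 1–11)

Step 1
Reactants: 1 L-glutamic acid
Product: 2 (S)-5-oxotetrahydrofuran-2-carboxylic acid
Conditions: NaNO2, aq HCl, 0 °C to rt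
Reagents that add atoms: none
Why: Diazotisation with double inversion through the α-lactone lets the γ-carboxyl close the butyrolactone with net retention, so C6 (S) comes from the chiral pool.

Step 2
Reactants: 2 (S)-5-oxotetrahydrofuran-2-carboxylic acid
Product: 3 (S)-5-oxotetrahydrofuran-2-carbonyl chloride
Conditions: (COCl)2, DMF (cat.), CH2Cl2, rt
Reagents that add atoms: oxalyl chloride ClC(=O)C(=O)Cl
Why: Acid chloride formation under base-free conditions leaves the α-acyloxy centre C6 untouched.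

Step 3
Reactants: 3 (S)-5-oxotetrahydrofuran-2-carbonyl chloride
Product: 4 (S)-5-[3-(trimethylsilyl)prop-2-ynoyl]dihydrofuran-2(3H)-one
Conditions: Me3SiC≡CSiMe3, AlCl3, CH2Cl2, 0 °C
Reagents that add atoms: bis(trimethylsilyl)acetylene C[Si](C)(C)C#C[Si](C)(C)C
Why: Friedel–Crafts-type ipso-acylation of the alkynylsilane gives the ynone (C4, C15) without base, so C6 is not epimerised.

Step 4
Reactants: 4 (S)-5-[3-(trimethylsilyl)prop-2-ynoyl]dihydrofuran-2(3H)-one
Product: 5 (S)-5-[(R)-1-hydroxy-3-(trimethylsilyl)prop-2-yn-1-yl]dihydrofuran-2(3H)-one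
Conditions: Ru[(S,S)-TsNCHPhCHPhNH](p-cymene) (1 mol%), i-PrOH, rt
Reagents that add atoms: none
Why: Noyori asymmetric transfer hydrogenation of alkynyl ketones is catalyst controlled, and the (S,S)-complex attacks the face that gives (S)-alkynols from alkyl alkynyl ketones, which here is C5 = R because C6 outranks the alkyne.

Step 5
Reactants: 5 (S)-5-[(R)-1-hydroxy-3-(trimethylsilyl)prop-2-yn-1-yl]dihydrofuran-2(3H)-one
Product: 6 (S)-5-[(R)-1-(tert-butyldimethylsilyloxy)-3-(trimethylsilyl)prop-2-yn-1-yl]dihydrofuran-2(3H)-one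
Conditions: TBSOTf, 2,6-lutidine, CH2Cl2, −78 to 0 °C
Reagents that add atoms: TBSOTf CC(C)(C)[Si](C)(C)OS(=O)(=O)C(F)(F)F
Why: Silyl ether protection of the secondary alcohol with a hindered base does not touch the lactone or either stereocentre.

Step 6
Reactants: 6 (S)-5-[(R)-1-(tert-butyldimethylsilyloxy)-3-(trimethylsilyl)prop-2-yn-1-yl]dihydrofuran-2(3H)-one
Product: 7 (S)-5-[(R)-1-(tert-butyldimethylsilyloxy)prop-2-yn-1-yl]dihydrofuran-2(3H)-one
Conditions: AgNO3 (10 mol%), CH2Cl2–MeOH–H2O, rt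
Reagents that add atoms: none
Why: Silver-catalysed protodesilylation cleaves only the C(sp)–Si bond, so the O–TBS group and the lactone survive where carbonate or fluoride might not be selective.

Step 7
Reactants: 7 (S)-5-[(R)-1-(tert-butyldimethylsilyloxy)prop-2-yn-1-yl]dihydrofuran-2(3H)-one
Product: 8 (S)-5-[(S)-1-(tert-butyldimethylsilyloxy)-2-(triethylsilyl)prop-2-en-1-yl]dihydrofuran-2(3H)-one
Conditions: [Cp*Ru(MeCN)3]PF6 (2 mol%), Et3SiH, CH2Cl2, 0 °C to rt
Reagents that add atoms: triethylsilane CC[SiH](CC)CC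
Why: Trost hydrosilylation of a terminal alkyne is Markovnikov selective and puts silicon on C4 to give the 1,1-disubstituted vinylsilane (same geometry at C5, descriptor S only because Si raises the rank of C4).

Step 8
Reactants: 8 (S)-5-[(S)-1-(tert-butyldimethylsilyloxy)-2-(triethylsilyl)prop-2-en-1-yl]dihydrofuran-2(3H)-one
Product: 9 (S)-5-[(S)-1-(tert-butyldimethylsilyloxy)-2-iodoprop-2-en-1-yl]dihydrofuran-2(3H)-one
Conditions: NIS, MeCN, 0 °C to rt, dark
Reagents that add atoms: N-iodosuccinimide O=C1CCC(=O)N1I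
Why: Electrophilic iododesilylation is an ipso substitution through the β-silyl cation and gives the 2-iodoalkene regiospecifically.

Step 9
Reactants: 9 (S)-5-[(S)-1-(tert-butyldimethylsilyloxy)-2-iodoprop-2-en-1-yl]dihydrofuran-2(3H)-one
Product: 10 (S)-5-[(R)-1-(tert-butyldimethylsilyloxy)-2-methylidene-4-(triisopropylsilyl)but-3-yn-1-yl]dihydrofuran-2(3H)-one
Conditions: i-Pr3SiC≡CH, PdCl2(PPh3)2 (3 mol%), CuI (6 mol%), Et3N, THF, rt
Reagents that add atoms: (triisopropylsilyl)acetylene C#C[Si](C(C)C)(C(C)C)C(C)C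
Why: Sonogashira coupling of an unhindered vinyl iodide forms C3–C4 at room temperature while the lactone is still saturated and inert to palladium and amine.

Step 10
Reactants: 10 (S)-5-[(R)-1-(tert-butyldimethylsilyloxy)-2-methylidene-4-(triisopropylsilyl)but-3-yn-1-yl]dihydrofuran-2(3H)-one
Product: 12 3-(phenylselanyl) derivative of 10 (C11 epimers), via lithium enolate 11 (not isolated)
Conditions: LiN(i-Pr)2, THF, −78 °C; PhSeBr, −78 °C
Reagents that add atoms: benzeneselenenyl bromide Br[Se]c1ccccc1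
Why: The lactone α-CH2 is the only acidic site, so kinetic enolate selenenylation occurs at C11, and the new centre is erased in the next step.

Step 11
Reactants: 12 3-(phenylselanyl) derivative of 10
Product: 14 (S)-5-[(R)-1-(tert-butyldimethylsilyloxy)-2-methylidene-4-(triisopropylsilyl)but-3-yn-1-yl]furan-2(5H)-one (fragment 1), via selenoxide 13 (not isolated)
Conditions: 30% H2O2, pyridine, CH2Cl2, 0 °C to rt
Reagents that add atoms: none
Why: Selenoxide syn-elimination can only take a C7 hydrogen and gives the butenolide under near-neutral conditions that do not epimerise C6.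

## Fragment 2 (steps 12–18)

Step 12
Reactants: 15 (S)-lactic acid
Product: 16 (2S,5S)-2-tert-butyl-5-methyl-1,3-dioxolan-4-one
Conditions: t-BuCHO, TsOH·H2O (cat.), pentane, reflux (Dean–Stark); recrystallise from Et2O–pentane at −78 °C
Reagents that add atoms: pivalaldehyde CC(C)(C)C=O
Why: Acid-catalysed acetalisation (Seebach self-regeneration of stereocentres) favours the cis-dioxolanone, whose acetal centre is set by the lactate centre and purified by crystallisation.

Step 13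
Reactants: 16 (2S,5S)-2-tert-butyl-5-methyl-1,3-dioxolan-4-one
Product: 18 (2S,5R)-2-tert-butyl-5-methyl-5-(prop-2-en-1-yl)-1,3-dioxolan-4-one, via lithium enolate 17 (not isolated)
Conditions: LiN(i-Pr)2, THF, −78 °C; allyl bromide, −78 to −30 °C
Reagents that add atoms: allyl bromide C=CCBr
Why: The enolate is alkylated anti to the tert-butyl group, so allyl replaces hydrogen with retention and sets the quaternary C10 as R.

Step 14
Reactants: 18 (2S,5R)-2-tert-butyl-5-methyl-5-(prop-2-en-1-yl)-1,3-dioxolan-4-one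
Product: 19 (R)-2-methylpent-4-ene-1,2-diol
Conditions: LiAlH4, Et2O, 0 °C to rt; Fieser work-up
Reagents that add atoms: none
Why: Hydride reduction of the acylal-type ester frees the C1 primary alcohol and the C10 tertiary alcohol without touching the quaternary centre.

Step 15
Reactants: 19 (R)-2-methylpent-4-ene-1,2-diol
Product: 20 (R)-2,2,4-trimethyl-4-(prop-2-en-1-yl)-1,3-dioxolane
Conditions: Me2C(OMe)2, TsOH·H2O (cat.), CH2Cl2, rt
Reagents that add atoms: 2,2-dimethoxypropane COC(C)(C)OC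
Why: Transketalisation protects O1 and O10 in one operation as an acetonide that is stable to base, hydride and enolate chemistry.

Step 16
Reactants: 20 (R)-2,2,4-trimethyl-4-(prop-2-en-1-yl)-1,3-dioxolane
Product: 22 2-[(R)-2,2,4-trimethyl-1,3-dioxolan-4-yl]ethan-1-ol, via aldehyde 21 (not isolated)
Conditions: O3, CH2Cl2–MeOH, −78 °C; NaBH4, −78 °C to rt
Reagents that add atoms: ozone [O-][O+]=O
Why: Ozonolysis with reductive work-up removes the terminal carbon and leaves C8 as a primary alcohol.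

Step 17
Reactants: 22 2-[(R)-2,2,4-trimethyl-1,3-dioxolan-4-yl]ethan-1-ol
Product: 23 (R)-4-(2-iodoethyl)-2,2,4-trimethyl-1,3-dioxolane
Conditions: I2, PPh3, imidazole, CH2Cl2, 0 °C to rt
Reagents that add atoms: iodine II
Why: Appel-type iodination of an unhindered primary alcohol runs under buffered conditions that keep the acetonide.

Step 18
Reactants: 23 (R)-4-(2-iodoethyl)-2,2,4-trimethyl-1,3-dioxolane
Product: 24 (R)-2,2,4-trimethyl-4-(2-nitroethyl)-1,3-dioxolane (fragment 2)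
Conditions: NaNO2, DMF, rt
Reagents that add atoms: sodium nitrite [Na+].[O-]N=O
Why: Kornblum SN2 displacement of a primary iodide by nitrite gives the nitroalkane, and the minor nitrite ester is removed by chromatography.

## Coupling and completion (steps 19–31)

Step 19
Reactants: 14 butenolide (fragment 1); 24 nitroalkane (fragment 2)
Product: 25 (4R,5S)-5-[(1R)-1-(TBSO)-2-methylidene-4-(TIPS)but-3-yn-1-yl]-4-{1-nitro-2-[(4R)-2,2,4-trimethyl-1,3-dioxolan-4-yl]ethyl}dihydrofuran-2(3H)-one (C8 epimers)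
Conditions: DBU (0.2 equiv), MeCN, 0 °C to rt
Reagents that add atoms: none
Why: In this intermolecular nitro-Michael addition the soft nitronate attacks C7 on the butenolide face anti to the branched C6 side chain, giving the trans lactone (C7 R), and the C8 epimer mixture does not matter.

Step 20
Reactants: 25 nitro lactone
Product: 28 (4S,5S)-5-[(1R)-1-(TBSO)-2-methylidene-4-(TIPS)but-3-yn-1-yl]-4-{[(4R)-2,2,4-trimethyl-1,3-dioxolan-4-yl]acetyl}dihydrofuran-2(3H)-one, via sodium nitronate 26 (not isolated), via imine 27 (not isolated)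
Conditions: NaOMe (1.05 equiv), MeOH–THF, 0 °C; then aq TiCl3, NH4OAc (pH 6), 0 °C to rt
Reagents that add atoms: water O
Why: The McMurry reductive Nef reaction at buffered pH spares enyne, silyl groups, acetonide and lactone, and C7 keeps its geometry because trans is also the thermodynamic arrangement (descriptor S only because the C8 ketone outranks C6).

Step 21
Reactants: 28 keto lactone
Product: 29 (4R,5S)-5-[(1R)-1-(TBSO)-2-methylidene-4-(TIPS)but-3-yn-1-yl]-4-{(1R)-1-hydroxy-2-[(4R)-2,2,4-trimethyl-1,3-dioxolan-4-yl]ethyl}dihydrofuran-2(3H)-one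
Conditions: LiBH(s-Bu)3, THF, −78 °C; H2O
Reagents that add atoms: none
Why: In this Felkin–Anh reduction the C7–C6 bond with its bulky side chain lies perpendicular to the carbonyl and the bulky hydride enters anti to it past H7, giving C8 = R, with any 8S epimer separable and recyclable by oxidation.

Step 22
Reactants: 29 hydroxy lactone
Product: 31 3-[(dimethylamino)methyl] derivative of 29 (C11 epimers), via dilithio enolate alkoxide 30 (not isolated)
Conditions: LiN(i-Pr)2 (3 equiv), THF, −78 °C; CH2=NMe2 I, −78 to 0 °C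
Reagents that add atoms: N,N-dimethylmethyleneiminium iodide C=[N+](C)C.[I-]
Why: In this Mannich reaction with Eschenmoser's salt the alkoxide is only a spectator, carbon C13 is placed on C11, and the new centre is erased in the next step.

Step 23
Reactants: 31 Mannich base
Product: 33 (4R,5S)-5-[(1R)-1-(TBSO)-2-methylidene-4-(TIPS)but-3-yn-1-yl]-4-{(1R)-1-hydroxy-2-[(4R)-2,2,4-trimethyl-1,3-dioxolan-4-yl]ethyl}-3-methylidenedihydrofuran-2(3H)-one, via trimethylammonium iodide 32 (not isolated)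
Conditions: MeI, THF–MeOH, rt; then aq NaHCO3, CH2Cl2, rt
Reagents that add atoms: none
Why: Quaternisation followed by mild E1cB (Hofmann-type) elimination gives only the exocyclic C11=C13 alkene, and every later step is free of amines, palladium and carbon nucleophiles that could attack it.

Step 24
Reactants: 33 α-methylene lactone alcohol
Product: 34 8-O-(3-methylbutanoyl) ester of 33
Conditions: isovaleric anhydride, DMAP (cat.), Et3N, CH2Cl2, rt
Reagents that add atoms: isovaleric anhydride CC(C)CC(=O)OC(=O)CC(C)C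
Why: DMAP-catalysed acylation of the only free hydroxyl installs the ester with retention at C8, after all enolate chemistry is finished.

Step 25
Reactants: 34 isovalerate
Product: 36 iodoalkyne (C2–I in place of C2–TIPS in 34), via silver acetylide 35 (not isolated)
Conditions: AgF, NIS, MeCN, rt, dark
Reagents that add atoms: N-iodosuccinimide O=C1CCC(=O)N1I
Why: Silver-assisted cleavage of the C(sp)–Si bond gives the acetylide, which is iodinated in situ, and this is much faster than attack on the hindered secondary TBS ether.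

Step 26
Reactants: 36 iodoalkyne
Product: 37 1,10-diol (acetonide of 36 removed)
Conditions: TFA–H2O (10:1), CH2Cl2, 0 °C
Reagents that add atoms: none
Why: Brief acid hydrolysis opens the strained acetonide on the quaternary carbon faster than the secondary TBS ether, and ester, lactone and iodoalkyne are acid stable.

Step 27
Reactants: 37 1,10-diol
Product: 38 C1 aldehyde with free C10 tertiary alcohol
Conditions: Dess–Martin periodinane, CH2Cl2, 0 °C to rt
Reagents that add atoms: none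
Why: Dess–Martin oxidation converts the only oxidisable (primary) alcohol into a non-enolisable α-hydroxy aldehyde without glycol cleavage.

Step 28
Reactants: 38 iodoalkyne aldehyde
Product: 40 ten-membered enyne carbinol: 1,10-dihydroxy-5-O-TBS-8-O-isovaleryl-germacra-4(15),11(13)-dien-2-yn-12,6-olide (5R,6S,7R,8R,10R; C1 epimers), via alkynylchromium dichloride 39 (not isolated)
Conditions: CrCl2 (10 equiv), NiCl2 (1 mol%), THF, 2 mM, rt
Reagents that add atoms: none
Why: In this Nozaki–Hiyama–Kishi macrocyclisation the alkynylchromium species adds only to the aldehyde, tolerating ester, lactone, acrylate and free hydroxyl, and the C1 carbinol configuration is irrelevant.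

Step 29
Reactants: 40 ten-membered enyne carbinol
Product: 41 ten-membered 10-hydroxy-1-oxo-2-yne (ynone)
Conditions: Dess–Martin periodinane, CH2Cl2, rt
Reagents that add atoms: none
Why: Dess–Martin oxidation of the secondary propargylic alcohol next to a tertiary alcohol gives the α'-hydroxy ynone and removes the C1 stereocentre.

Step 30
Reactants: 41 hydroxy ynone
Product: 42 5-O-TBS ether of the target
Conditions: (4-CF3C6H4)3PAuCl (5 mol%), AgOTf (5 mol%), toluene, rt
Reagents that add atoms: none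
Why: Cationic gold activates the ynone for transannular 5-endo-dig oxa-Michael cycloisomerisation of the C10 hydroxyl onto C3, forming the 3(2H)-furanone with C10 unchanged and O5 still protected.

Step 31
Reactants: 42 5-O-TBS ether of the target
Product: 43 CNP0409337.2
Conditions: HF·pyridine, pyridine, THF, 0 °C to rt
Reagents that add atoms: none
Why: Buffered fluoride desilylation frees the C5 allylic alcohol (R) without base, so the α-methylene lactone, dienone and ester stay intact.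

## Compound list
1 | L-glutamic acid | N[C@@H](CCC(=O)O)C(=O)O | starting material
2 | (S)-5-oxotetrahydrofuran-2-carboxylic acid | O=C1O[C@H](C(=O)O)CC1 | intermediate
3 | (S)-5-oxotetrahydrofuran-2-carbonyl chloride | O=C1O[C@H](C(=O)Cl)CC1 | intermediate
4 | (S)-5-[3-(trimethylsilyl)prop-2-ynoyl]dihydrofuran-2(3H)-one | O=C1O[C@H](C(=O)C#C[Si](C)(C)C)CC1 | intermediate
5 | (S)-5-[(R)-1-hydroxy-3-(trimethylsilyl)prop-2-yn-1-yl]dihydrofuran-2(3H)-one | O=C1O[C@H]([C@H](O)C#C[Si](C)(C)C)CC1 | intermediate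
6 | TBS ether of 5 (5R,6S) | O=C1O[C@H]([C@H](O[Si](C)(C)C(C)(C)C)C#C[Si](C)(C)C)CC1 | intermediate
7 | (S)-5-[(R)-1-(TBSO)prop-2-yn-1-yl]dihydrofuran-2(3H)-one | O=C1O[C@H]([C@H](O[Si](C)(C)C(C)(C)C)C#C)CC1 | intermediate
8 | (S)-5-[(S)-1-(TBSO)-2-(triethylsilyl)prop-2-en-1-yl]dihydrofuran-2(3H)-one | O=C1O[C@H]([C@H](O[Si](C)(C)C(C)(C)C)C(=C)[Si](CC)(CC)CC)CC1 | intermediate
9 | (S)-5-[(S)-1-(TBSO)-2-iodoprop-2-en-1-yl]dihydrofuran-2(3H)-one | O=C1O[C@H]([C@H](O[Si](C)(C)C(C)(C)C)C(=C)I)CC1 | intermediate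
10 | (S)-5-[(R)-1-(TBSO)-2-methylidene-4-(TIPS)but-3-yn-1-yl]dihydrofuran-2(3H)-one | O=C1O[C@H]([C@H](O[Si](C)(C)C(C)(C)C)C(=C)C#C[Si](C(C)C)(C(C)C)C(C)C)CC1 | intermediate
11 | lithium enolate of 10 | [Li+].[O-]C1=CC[C@@H]([C@H](O[Si](C)(C)C(C)(C)C)C(=C)C#C[Si](C(C)C)(C(C)C)C(C)C)O1 | intermediate
12 | 3-(phenylselanyl) derivative of 10 (C11 epimers) | O=C1O[C@H]([C@H](O[Si](C)(C)C(C)(C)C)C(=C)C#C[Si](C(C)C)(C(C)C)C(C)C)CC1[Se]c1ccccc1 | intermediate
13 | selenoxide of 12 | O=C1O[C@H]([C@H](O[Si](C)(C)C(C)(C)C)C(=C)C#C[Si](C(C)C)(C(C)C)C(C)C)CC1[Se](=O)c1ccccc1 | intermediate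
14 | (S)-5-[(R)-1-(TBSO)-2-methylidene-4-(TIPS)but-3-yn-1-yl]furan-2(5H)-one (fragment 1) | O=C1O[C@H]([C@H](O[Si](C)(C)C(C)(C)C)C(=C)C#C[Si](C(C)C)(C(C)C)C(C)C)C=C1 | intermediate
15 | (S)-lactic acid | C[C@H](O)C(=O)O | starting material
16 | (2S,5S)-2-tert-butyl-5-methyl-1,3-dioxolan-4-one | C[C@@H]1O[C@H](C(C)(C)C)OC1=O | intermediate
17 | lithium enolate of 16 | [Li+].CC1=C([O-])O[C@@H](C(C)(C)C)O1 | intermediate
18 | (2S,5R)-2-tert-butyl-5-methyl-5-(prop-2-en-1-yl)-1,3-dioxolan-4-one | C[C@]1(CC=C)O[C@H](C(C)(C)C)OC1=O | intermediate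
19 | (R)-2-methylpent-4-ene-1,2-diol | C=CC[C@@](CO)(C)O | intermediate
20 | (R)-2,2,4-trimethyl-4-(prop-2-en-1-yl)-1,3-dioxolane | C=CC[C@@]1(C)OC(C)(C)OC1 | intermediate
21 | 2-[(R)-2,2,4-trimethyl-1,3-dioxolan-4-yl]acetaldehyde | O=CC[C@@]1(C)OC(C)(C)OC1 | intermediate
22 | 2-[(R)-2,2,4-trimethyl-1,3-dioxolan-4-yl]ethan-1-ol | OCC[C@@]1(C)OC(C)(C)OC1 | intermediate
23 | (R)-4-(2-iodoethyl)-2,2,4-trimethyl-1,3-dioxolane | ICC[C@@]1(C)OC(C)(C)OC1 | intermediate
24 | (R)-2,2,4-trimethyl-4-(2-nitroethyl)-1,3-dioxolane (fragment 2) | O=[N+]([O-])CC[C@@]1(C)OC(C)(C)OC1 | intermediate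
25 | nitro lactone (5R,6S,7R,10R; C8 epimers) | C1C(=O)O[C@H]([C@H](O[Si](C)(C)C(C)(C)C)C(=C)C#C[Si](C(C)C)(C(C)C)C(C)C)[C@H]1C([N+](=O)[O-])C[C@@]1(C)OC(C)(C)OC1 | intermediate
26 | sodium nitronate of 25 | C1C(=O)O[C@H]([C@H](O[Si](C)(C)C(C)(C)C)C(=C)C#C[Si](C(C)C)(C(C)C)C(C)C)[C@H]1C(=[N+]([O-])[O-])C[C@@]1(C)OC(C)(C)OC1.[Na+] | intermediate
27 | C8 imine | C1C(=O)O[C@H]([C@H](O[Si](C)(C)C(C)(C)C)C(=C)C#C[Si](C(C)C)(C(C)C)C(C)C)[C@H]1C(=N)C[C@@]1(C)OC(C)(C)OC1 | intermediate
28 | keto lactone (5R,6S,7S,10R) | C1C(=O)O[C@H]([C@H](O[Si](C)(C)C(C)(C)C)C(=C)C#C[Si](C(C)C)(C(C)C)C(C)C)[C@H]1C(=O)C[C@@]1(C)OC(C)(C)OC1 | intermediate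
29 | hydroxy lactone (5R,6S,7R,8R,10R) | C1C(=O)O[C@H]([C@H](O[Si](C)(C)C(C)(C)C)C(=C)C#C[Si](C(C)C)(C(C)C)C(C)C)[C@H]1[C@H](O)C[C@@]1(C)OC(C)(C)OC1 | intermediate
30 | dilithio enolate alkoxide of 29 | [Li+].[Li+].[O-]C1=C[C@H]([C@H]([O-])C[C@@]2(C)OC(C)(C)OC2)[C@@H]([C@H](O[Si](C)(C)C(C)(C)C)C(=C)C#C[Si](C(C)C)(C(C)C)C(C)C)O1 | intermediate
31 | Mannich base, 11-(dimethylaminomethyl) lactone (C11 epimers) | CN(C)CC1C(=O)O[C@H]([C@H](O[Si](C)(C)C(C)(C)C)C(=C)C#C[Si](C(C)C)(C(C)C)C(C)C)[C@H]1[C@H](O)C[C@@]1(C)OC(C)(C)OC1 | intermediate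
32 | trimethylammonium iodide of 31 | C[N+](C)(C)CC1C(=O)O[C@H]([C@H](O[Si](C)(C)C(C)(C)C)C(=C)C#C[Si](C(C)C)(C(C)C)C(C)C)[C@H]1[C@H](O)C[C@@]1(C)OC(C)(C)OC1.[I-] | intermediate
33 | α-methylene lactone alcohol (5R,6S,7R,8R,10R) | C=C1C(=O)O[C@H]([C@H](O[Si](C)(C)C(C)(C)C)C(=C)C#C[Si](C(C)C)(C(C)C)C(C)C)[C@H]1[C@H](O)C[C@@]1(C)OC(C)(C)OC1 | intermediate
34 | 8-O-isovalerate of 33 | C=C1C(=O)O[C@H]([C@H](O[Si](C)(C)C(C)(C)C)C(=C)C#C[Si](C(C)C)(C(C)C)C(C)C)[C@H]1[C@H](OC(=O)CC(C)C)C[C@@]1(C)OC(C)(C)OC1 | intermediate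
35 | silver acetylide | C=C1C(=O)O[C@H]([C@H](O[Si](C)(C)C(C)(C)C)C(=C)C#C[Ag])[C@H]1[C@H](OC(=O)CC(C)C)C[C@@]1(C)OC(C)(C)OC1 | intermediate
36 | iodoalkyne | C=C1C(=O)O[C@H]([C@H](O[Si](C)(C)C(C)(C)C)C(=C)C#CI)[C@H]1[C@H](OC(=O)CC(C)C)C[C@@]1(C)OC(C)(C)OC1 | intermediate
37 | iodoalkyne 1,10-diol | C=C1C(=O)O[C@H]([C@H](O[Si](C)(C)C(C)(C)C)C(=C)C#CI)[C@H]1[C@H](OC(=O)CC(C)C)C[C@@](CO)(C)O | intermediate
38 | iodoalkyne C1 aldehyde | C=C1C(=O)O[C@H]([C@H](O[Si](C)(C)C(C)(C)C)C(=C)C#CI)[C@H]1[C@H](OC(=O)CC(C)C)C[C@@](C=O)(C)O | intermediate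
39 | alkynylchromium dichloride | C=C1C(=O)O[C@H]([C@H](O[Si](C)(C)C(C)(C)C)C(=C)C#C[Cr](Cl)Cl)[C@H]1[C@H](OC(=O)CC(C)C)C[C@@](C=O)(C)O | intermediate
40 | ten-membered enyne carbinol (5R,6S,7R,8R,10R; C1 epimers) | C=C1C(=O)O[C@H]2[C@H]1[C@H](OC(=O)CC(C)C)C[C@@](C)(O)C(O)C#CC(=C)[C@H]2O[Si](C)(C)C(C)(C)C | intermediate
41 | ten-membered hydroxy ynone | C=C1C(=O)O[C@H]2[C@H]1[C@H](OC(=O)CC(C)C)C[C@@](C)(O)C(=O)C#CC(=C)[C@H]2O[Si](C)(C)C(C)(C)C | intermediate
42 | 5-O-TBS ether of the target | C=C1C(=O)O[C@H]2[C@H]1[C@H](OC(=O)CC(C)C)C[C@@]1(C)OC(=CC1=O)C(=C)[C@H]2O[Si](C)(C)C(C)(C)C | intermediate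
43 | CNP0409337.2, (5R,6S,7R,8R,10R)-5-hydroxy-8-(3-methylbutanoyloxy)-1-oxo-3,10-epoxygermacra-2,4(15),11(13)-trien-12,6-olide | C=C1C(=O)O[C@H]2[C@H]1[C@H](OC(=O)CC(C)C)C[C@@]1(C)OC(=CC1=O)C(=C)[C@H]2O | target

## Step count and risks
Total step count: 31.
Longest linear sequence: 24 steps (steps 1–11, then 19–31).

**Step 19 (nitro-Michael coupling).** The hindered nitronate may add slowly. DBU may instead deprotonate C6 of 14 and expel the C5 silyloxy group. The fallback swaps the nitronate for a sulfur-stabilised carbanion that reacts irreversibly at −78 °C. It sets out from alkene 20 (with 14) and comes back at ketone 28. Ozonolysis of 20 with Me2S work-up gives aldehyde 21, this time isolated. 1,3-Propanedithiol with MgBr2·OEt2 converts it into the dithiane F1. n-BuLi in THF–DMPU gives the 2-lithiodithiane F2. Its 1,4-addition to 14, anti to the C6 side chain, gives after protonation the dithiane lactone F3. PhI(OCOCF3)2 in aqueous MeCN then unmasks 28.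

**Step 21 (C8 reduction).** C6 and C11 differ only moderately in size as seen from the ketone, so the facial bias may be low or even reversed. The fallback uses inversion instead of direct delivery. It sets out from ketone 28 and comes back at alcohol 29. Reduction with NaBH4–CeCl3 and separation gives the 8S alcohol F4. A Mitsunobu reaction (4-nitrobenzoic acid, DIAD, PPh3) turns it into the 8R 4-nitrobenzoate F5. K2CO3 in MeOH at 0 °C releases 29.

**Step 28 (ring closure to the cyclodecenyne).** Strain in the ten-membered alkyne may favour oligomers. The fallback closes a more flexible, alkyne-free ring by an intramolecular boron aldol reaction and builds the furanone from a 1,3-diketone. It sets out from ester 34 and comes back at 42.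
- AgF in MeCN followed by dilute acid gives the terminal enyne F6.
- Ph3PAuNTf2-catalysed Markovnikov hydration in aqueous dioxane gives the methyl enone F7.
- TFA–H2O gives the keto diol F8.
- Dess–Martin oxidation gives the keto aldehyde F9.
- c-Hex2BCl and Et3N at high dilution enolise only the methyl ketone and close C1–C2 to the macrocyclic aldol F10.
- Dess–Martin oxidation gives the hydroxy 1,3-diketone F11.
- TsOH-catalysed cyclodehydration of the C10 hydroxyl onto C3 gives 42.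

## Further compounds
F1 | step 19 | 2-{[(R)-2,2,4-trimethyl-1,3-dioxolan-4-yl]methyl}-1,3-dithiane | C1CSC(SC1)C[C@@]1(C)OC(C)(C)OC1
F2 | step 19 | 2-lithio derivative of F1 | [Li]C1(C[C@@]2(C)OC(C)(C)OC2)SCCCS1
F3 | step 19 | dithiane lactone (C8 as 1,3-dithiane; 5R,6S,10R, trans lactone) | C1C(=O)O[C@H]([C@H](O[Si](C)(C)C(C)(C)C)C(=C)C#C[Si](C(C)C)(C(C)C)C(C)C)[C@H]1C1(SCCCS1)C[C@@]1(C)OC(C)(C)OC1
F4 | step 21 | 8S epimer of 29 | C1C(=O)O[C@H]([C@H](O[Si](C)(C)C(C)(C)C)C(=C)C#C[Si](C(C)C)(C(C)C)C(C)C)[C@H]1[C@@H](O)C[C@@]1(C)OC(C)(C)OC1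
F5 | step 21 | 8R 4-nitrobenzoate of 29 | C1C(=O)O[C@H]([C@H](O[Si](C)(C)C(C)(C)C)C(=C)C#C[Si](C(C)C)(C(C)C)C(C)C)[C@H]1[C@H](OC(=O)c1ccc(cc1)[N+](=O)[O-])C[C@@]1(C)OC(C)(C)OC1
F6 | step 28 | terminal enyne (34 without TIPS) | C=C1C(=O)O[C@H]([C@H](O[Si](C)(C)C(C)(C)C)C(=C)C#C)[C@H]1[C@H](OC(=O)CC(C)C)C[C@@]1(C)OC(C)(C)OC1
F7 | step 28 | methyl enone (C3 ketone, C2 methyl) | C=C1C(=O)O[C@H]([C@H](O[Si](C)(C)C(C)(C)C)C(=C)C(C)=O)[C@H]1[C@H](OC(=O)CC(C)C)C[C@@]1(C)OC(C)(C)OC1
F8 | step 28 | keto diol | C=C1C(=O)O[C@H]([C@H](O[Si](C)(C)C(C)(C)C)C(=C)C(C)=O)[C@H]1[C@H](OC(=O)CC(C)C)C[C@@](CO)(C)O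
F9 | step 28 | keto aldehyde | C=C1C(=O)O[C@H]([C@H](O[Si](C)(C)C(C)(C)C)C(=C)C(C)=O)[C@H]1[C@H](OC(=O)CC(C)C)C[C@@](C=O)(C)O
F10 | step 28 | macrocyclic aldol (C1 epimers) | C=C1C(=O)O[C@H]2[C@H]1[C@H](OC(=O)CC(C)C)C[C@@](C)(O)C(O)CC(=O)C(=C)[C@H]2O[Si](C)(C)C(C)(C)C
F11 | step 28 | macrocyclic 10-hydroxy-1,3-diketone | C=C1C(=O)O[C@H]2[C@H]1[C@H](OC(=O)CC(C)C)C[C@@](C)(O)C(=O)CC(=O)C(=C)[C@H]2O[Si](C)(C)C(C)(C)C
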